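## Retrosynthetic overview
1. The C-3′ tertiary alcohol comes last, by Markovnikov hydration of an isopropenyl group, so it never needs protection.
2. The pyranone is the only ring that is built. The benzene ring is bought as resorcinol. A salicylaldehyde half is closed with Ph3P=C=C=O after the one non-chelated phenol has been methylated.
3. The key disconnection is C-1′–C-2′: C2v-symmetric 4,6-dihydroxyisophthalaldehyde plus a γ-isovaleryloxy-methallylchromium reagent. One enantioselective, syn-selective mono-addition breaks the symmetry, sets both stereocentres and delivers the isovalerate already on O-2′, so no diol has to be differentiated.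
4. The dialdehyde comes from resorcinol by double formylation. The allyl donor comes from methacrolein and isovaleryl chloride.

Assumption: the salen antipode that gives the (1R) carbinol is taken to be (S,S), by analogy with simple Cr(salen) allylations. If the first run (Mosher ester check) shows the opposite sense, the equally commercial (R,R) ligand is used and nothing else changes.

The target is (1′R,2′S), which is the syn (threo) 1′,2′-diol pattern. In the isopropenyl precursors the same spatial arrangement is named (1R,2R), because the CIP priorities at C-2′ change.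

## Route

**Step 1**
Reactants: 1 resorcinol
Product: 3 4,6-dihydroxyisophthalaldehyde, via 4,6-bis[(phenylimino)methyl]benzene-1,3-diol 2 (not isolated)
Conditions: PhN=CH–NHPh (2.5 equiv), neat, 150→180 °C, aniline distilled off; then 2 M HCl, EtOH, reflux
Reagents that add atoms: N,N′-diphenylformamidine, C(=Nc1ccccc1)Nc1ccccc1; water, O
Why: Formamidine (anil) formylation is an electrophilic aromatic substitution in which the amidine carbon attacks the two equivalent positions ortho to one OH and para to the other (C-2 is flanked on both sides), loss of aniline drives it, and acid hydrolysis of both o-hydroxy-anils frees the symmetric dialdehyde; no stereocentre is formed.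

**Step 2**
Reactants: 4 methacrolein; 5 isovaleryl chloride
Product: 7 3-chloro-2-methylprop-1-en-1-yl 3-methylbutanoate (E/Z mixture), via rac-1-chloro-2-methylprop-2-en-1-yl 3-methylbutanoate 6 (not isolated)
Conditions: ZnCl2 (2 mol %), CH2Cl2, −10 °C→rt; distil
Reagents that add atoms: none
Why: This is a Lewis-acid-catalysed addition of an acyl chloride to an enal, in which the α-chloroalkyl ester 6 from 1,2-addition ionises reversibly and collapses by allylic 1,3-chloride shift to the more stable conjugated enol ester with a primary allylic chloride; the E/Z ratio does not matter because the derived allylmetal equilibrates.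

**Step 3 (key step)**
Reactants: 3 4,6-dihydroxyisophthalaldehyde (1.5 equiv); 7 3-chloro-2-methylprop-1-en-1-yl 3-methylbutanoate (1.0 equiv)
Product: 10 (1R,2R)-1-(5-formyl-2,4-dihydroxyphenyl)-1-hydroxy-3-methylbut-3-en-2-yl 3-methylbutanoate, via 4,6-bis(trimethylsilyloxy)isophthalaldehyde 8 (not isolated), via (1R,2R)-1-[5-formyl-2,4-bis(trimethylsilyloxy)phenyl]-3-methyl-1-(trimethylsilyloxy)but-3-en-2-yl 3-methylbutanoate 9 (not isolated)
Conditions: (i) Me3SiCl (2.2 equiv), Et3N (2.3 equiv), THF, 0 °C→rt, filter under Ar, evaporate; (ii) 7, CrCl3 (10 mol %), (S,S)-N,N′-bis(3,5-di-tert-butylsalicylidene)-1,2-cyclohexanediamine (20 mol %), Et3N (40 mol %), Mn (3 equiv), Me3SiCl (1.5 equiv), MeCN, rt, 24–48 h; (iii) 10 % aq. citric acid, THF, 0 °C; chromatography removes the anti isomer and the bis-adduct and returns excess 3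
Reagents that add atoms: chlorotrimethylsilane, C[Si](C)(C)Cl (its Me3Si groups are carried only by 8 and 9 and are gone in 10)
Why: Proposed new method: two Cr(II) insert into the allylic C–Cl bond of 7, the γ-acyloxy-methallylchromium(III)–salen species adds through its oxygen-bearing γ-carbon to one of the two homotopic CHO groups of 8 in a closed six-membered transition state in which the ligand selects the aldehyde face (C-1′ R) and the ester-chelated Z-allyl geometry gives the syn relationship (C-2′), Me3SiCl releases the catalyst and Mn returns it to Cr(II), and mono-addition is favoured by the excess of 8 and by the loss of the electron-withdrawing partner CHO after the first addition; the closest known reaction is the Cr(salen)/Mn/Me3SiCl-catalysed enantioselective Nozaki–Hiyama–Kishi addition of 3-chloropropenyl pivalate to aromatic aldehydes, which gives syn-ene-diol monoesters, and the new elements are the 2-methyl donor and its use on a dialdehyde.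

**Step 4**
Reactants: 10 (1R,2R)-1-(5-formyl-2,4-dihydroxyphenyl)-1-hydroxy-3-methylbut-3-en-2-yl 3-methylbutanoate
Product: 11 (1R,2R)-1-(5-formyl-4-hydroxy-2-methoxyphenyl)-1-hydroxy-3-methylbut-3-en-2-yl 3-methylbutanoate
Conditions: MeI (1.1 equiv), KHCO3 (1.2 equiv), DMF, rt
Reagents that add atoms: iodomethane, CI
Why: In this Williamson etherification, as with 2,4-dihydroxybenzaldehyde, only the phenol para to CHO is free and acidic enough for bicarbonate while the ortho phenol is locked in a hydrogen bond to the aldehyde, and the weak base leaves the aliphatic OH protonated, so the 2′→1′ acyl shift and epimerisation are avoided.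

**Step 5**
Reactants: 11 (1R,2R)-1-(5-formyl-4-hydroxy-2-methoxyphenyl)-1-hydroxy-3-methylbut-3-en-2-yl 3-methylbutanoate
Product: 13 (1R,2R)-1-hydroxy-1-(7-methoxy-2-oxo-2H-chromen-6-yl)-3-methylbut-3-en-2-yl 3-methylbutanoate, via aryl (triphenylphosphoranylidene)acetate of 11 at its phenol oxygen 12 (not isolated)
Conditions: Ph3P=C=C=O (1.05 equiv), toluene (0.02 M), 60–80 °C
Reagents that add atoms: (triphenylphosphoranylidene)ketene (Bestmann ylide), O=C=C=P(c1ccccc1)(c1ccccc1)c1ccccc1
Why: In the Bestmann ylide coumarin synthesis the acidic phenol O–H adds to the cumulated ylide much faster than the hindered secondary alcohol, and the resulting ester ylide closes by an intramolecular Wittig reaction on the ortho aldehyde, which can only give the cis ring alkene; the conditions are neutral, so both stereocentres and the ester position are untouched.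

**Step 6**
Reactants: 13 (1R,2R)-1-hydroxy-1-(7-methoxy-2-oxo-2H-chromen-6-yl)-3-methylbut-3-en-2-yl 3-methylbutanoate
Product: 14 (1R,2S)-1,3-dihydroxy-1-(7-methoxy-2-oxo-2H-chromen-6-yl)-3-methylbutan-2-yl 3-methylbutanoate (target)
Conditions: Co(acac)2 (20 mol %), PhSiH3 (2.5 equiv), O2 (1 atm), THF, rt
Reagents that add atoms: dioxygen, O=O
Why: In the Mukaiyama hydration, hydrogen-atom transfer from Co–H goes to the CH2 end of the electron-neutral 1,1-disubstituted alkene far faster than to the 1,2-disubstituted, electron-poor coumarin C3=C4 bond, the tertiary radical is trapped by O2 faster than any 1,2-acyloxy shift, and the peroxide is reduced by the silane; C-3′ is not stereogenic and C-1′/C-2′ are not involved.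

## Compound list
1 | resorcinol | Oc1cccc(O)c1 | starting material
2 | 4,6-bis[(phenylimino)methyl]benzene-1,3-diol | Oc1cc(O)c(C=Nc2ccccc2)cc1C=Nc1ccccc1 | intermediate (not isolated)
3 | 4,6-dihydroxyisophthalaldehyde | O=Cc1cc(C=O)c(O)cc1O | intermediate
4 | methacrolein | CC(=C)C=O | starting material
5 | isovaleryl chloride | CC(C)CC(=O)Cl | starting material
6 | rac-1-chloro-2-methylprop-2-en-1-yl 3-methylbutanoate | CC(C)CC(=O)OC(Cl)C(C)=C | intermediate (not isolated)
7 | 3-chloro-2-methylprop-1-en-1-yl 3-methylbutanoate (E/Z mixture) | CC(C)CC(=O)OC=C(C)CCl | intermediate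
8 | 4,6-bis(trimethylsilyloxy)isophthalaldehyde | C[Si](C)(C)Oc1cc(O[Si](C)(C)C)c(C=O)cc1C=O | intermediate (not isolated)
9 | (1R,2R)-1-[5-formyl-2,4-bis(trimethylsilyloxy)phenyl]-3-methyl-1-(trimethylsilyloxy)but-3-en-2-yl 3-methylbutanoate | C[Si](C)(C)Oc1cc(O[Si](C)(C)C)c(C=O)cc1[C@@H](O[Si](C)(C)C)[C@H](OC(=O)CC(C)C)C(C)=C | intermediate (not isolated)
10 | (1R,2R)-1-(5-formyl-2,4-dihydroxyphenyl)-1-hydroxy-3-methylbut-3-en-2-yl 3-methylbutanoate | Oc1cc(O)c(C=O)cc1[C@@H](O)[C@H](OC(=O)CC(C)C)C(C)=C | intermediate
11 | (1R,2R)-1-(5-formyl-4-hydroxy-2-methoxyphenyl)-1-hydroxy-3-methylbut-3-en-2-yl 3-methylbutanoate | COc1cc(O)c(C=O)cc1[C@@H](O)[C@H](OC(=O)CC(C)C)C(C)=C | intermediate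
12 | aryl (triphenylphosphoranylidene)acetate of 11 (ester ylide on the phenol oxygen) | COc1cc(OC(=O)C=P(c2ccccc2)(c2ccccc2)c2ccccc2)c(C=O)cc1[C@@H](O)[C@H](OC(=O)CC(C)C)C(C)=C | intermediate (not isolated)
13 | (1R,2R)-1-hydroxy-1-(7-methoxy-2-oxo-2H-chromen-6-yl)-3-methylbut-3-en-2-yl 3-methylbutanoate | COc1cc2oc(=O)ccc2cc1[C@@H](O)[C@H](OC(=O)CC(C)C)C(C)=C | intermediate
14 | (1R,2S)-1,3-dihydroxy-1-(7-methoxy-2-oxo-2H-chromen-6-yl)-3-methylbutan-2-yl 3-methylbutanoate (CNP0260807.1) | COc1cc2oc(=O)ccc2cc1[C@@H](O)[C@H](OC(=O)CC(C)C)C(C)(C)O | target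

## Step count and risks
Total steps: 6. Longest linear sequence: 5 (steps 1, 3, 4, 5, 6).

**Most likely to fail, first: step 3.** The risks are mono- versus bis-addition, the lability of the aryl silyl ethers, pinacol coupling, and unknown syn selectivity and ee with the 2-methyl donor.

The fallback sets out from 3 and breaks the symmetry at oxygen instead of at carbon.
- One equivalent of MeI with KHCO3 in DMF gives 4-hydroxy-6-methoxyisophthalaldehyde F1.
- The Bestmann ylide adds to its only phenol to give 2,4-diformyl-5-methoxyphenyl (triphenylphosphoranylidene)acetate F2.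
- F2 closes in the flask to 7-methoxy-2-oxo-2H-chromene-6-carbaldehyde F3.
- This phenol-free mono-aldehyde takes up 7 under the same Cr(salen)/Mn/Me3SiCl catalysis to give the 1′-O-trimethylsilyl ether of 13 F4.
- Citric acid work-up then gives 13, where the fallback comes back to the route. Compounds 10 and 11 are bypassed.

**Second: step 5.** The ylide may also add to the benzylic alcohol, or the ester ylide may react intermolecularly.

The fallback sets out from 11 and needs no O–H selectivity.
- Ph3P=CHCO2Me in CH2Cl2 at rt gives methyl (E)-3-{2-hydroxy-4-methoxy-5-[(1R,2R)-1-hydroxy-3-methyl-2-(3-methylbutanoyloxy)but-3-en-1-yl]phenyl}acrylate F5.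
- Irradiation at 365 nm in dilute MeCN turns it into the (Z)-acrylate isomer F6.
- F6 lactonises spontaneously with loss of methanol to 13, where the fallback rejoins.

**Third: step 6.** The risks are competing hydrogen-atom transfer to the coumarin C3=C4 bond or persistent peroxide.

The fallback sets out from 13 and replaces the radical hydration by an ionic sequence followed by a reduction.
- mCPBA in CH2Cl2 epoxidises only the electron-neutral alkene and gives the 2-methyloxiran-2-yl analogue of 13 (both epimers at the new centre) F7.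
- LiI/AcOH in THF opens it at the CH2 terminus to the iodohydrin with a C(CH3)(OH)CH2I terminus F8.
- Bu3SnH with Et3B/air at rt removes the iodine, which erases the extra stereocentre and gives 14 directly.

## Further compounds
F1 | step 3 | 4-hydroxy-6-methoxyisophthalaldehyde | COc1cc(O)c(C=O)cc1C=O
F2 | step 3 | 2,4-diformyl-5-methoxyphenyl (triphenylphosphoranylidene)acetate | COc1cc(OC(=O)C=P(c2ccccc2)(c2ccccc2)c2ccccc2)c(C=O)cc1C=O
F3 | step 3 | 7-methoxy-2-oxo-2H-chromene-6-carbaldehyde | COc1cc2oc(=O)ccc2cc1C=O
F4 | step 3 | 1′-O-trimethylsilyl ether of 13 | COc1cc2oc(=O)ccc2cc1[C@@H](O[Si](C)(C)C)[C@H](OC(=O)CC(C)C)C(C)=C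
F5 | step 5 | methyl (E)-3-{2-hydroxy-4-methoxy-5-[(1R,2R)-1-hydroxy-3-methyl-2-(3-methylbutanoyloxy)but-3-en-1-yl]phenyl}acrylate | COC(=O)/C=C/c1cc([C@@H](O)[C@H](OC(=O)CC(C)C)C(C)=C)c(OC)cc1O
F6 | step 5 | (Z)-acrylate isomer of F5 | COC(=O)/C=C\c1cc([C@@H](O)[C@H](OC(=O)CC(C)C)C(C)=C)c(OC)cc1O
F7 | step 6 | 2-methyloxiran-2-yl analogue of 13 (epimers at the oxirane carbon) | COc1cc2oc(=O)ccc2cc1[C@@H](O)[C@H](OC(=O)CC(C)C)C1(C)CO1
F8 | step 6 | iodohydrin with C(CH3)(OH)CH2I terminus (epimers at C-3′) | COc1cc2oc(=O)ccc2cc1[C@@H](O)[C@H](OC(=O)CC(C)C)C(C)(O)CI
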